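**Plan**

- Retrosynthesis: remove the three O-benzyl groups, then cut the C3–C4 bond of ring C to give a ring A aroyl chloride and a racemic ring B benzylic chloride joined through the O1–C2 ether (14). Next cut O1–C2 to salicylaldehyde 8 and aryloxirane 11, and take the C4 carbon off the symmetric phenol 6.
- Forward: phenol 6 (from a gallate) is ortho-formylated and joined to ring B by epoxide opening, which makes O1–C2. The aldehyde is oxidized and both OH groups are turned into chlorides. Ring C, the only ring to be built, is closed by an enantioconvergent nickel-catalyzed reductive acyl–benzyl coupling, and hydrogenolysis finishes the route.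
- Enabling feature: C3 is benzylic to ring B, so it can exist as a stabilized radical. It is linked through C2–O1–C8a–C4a to the ring A carboxyl carbon C4, so capture of that radical by an acyl nickel at C4 closes the six-membered ring C.
- Stereochemistry: the single stereocenter C3 (R) is set by the chiral bis(oxazoline)–nickel catalyst in the ring closure, with both enantiomers of 14 converging. No base is used after that point, and the end deprotection is neutral.

Key step: step 11

Remark: compounds 1 and 9 are taken as purchasable. The sense of induction of the ligand in step 11 cannot be predicted with certainty, so the route is written for the ligand antipode that delivers 3R, which is identified from the first run.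

**Route**

Step 1
Reactants: 1 methyl 3,5-dihydroxy-4-methoxybenzoate
Product: 2 methyl 3,5-bis(benzyloxy)-4-methoxybenzoate
Conditions: BnBr (2.3 equiv), K2CO3, DMF, 60 °C
Reagents that add atoms: benzyl bromide, BrCc1ccccc1
Why: Williamson benzylation of both phenols should proceed cleanly, and the methyl ester is inert to carbonate.

Step 2
Reactants: 2 methyl 3,5-bis(benzyloxy)-4-methoxybenzoate
Product: 3 [3,5-bis(benzyloxy)-4-methoxyphenyl]methanol
Conditions: LiAlH4, THF, 0 °C to rt
Reagents that add atoms: none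
Why: Hydride reduction of the ester to the primary benzylic alcohol leaves aryl benzyl ethers untouched.

Step 3
Reactants: 3 [3,5-bis(benzyloxy)-4-methoxyphenyl]methanol
Product: 4 3,5-bis(benzyloxy)-4-methoxybenzaldehyde
Conditions: activated MnO2 (excess), CH2Cl2, rt
Reagents that add atoms: none
Why: Selective MnO2 oxidation of a benzylic alcohol should stop at the aldehyde.

Step 4
Reactants: 4 3,5-bis(benzyloxy)-4-methoxybenzaldehyde
Product: 6 3,5-bis(benzyloxy)-4-methoxyphenol, via 3,5-bis(benzyloxy)-4-methoxyphenyl formate 5 (not isolated)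
Conditions: mCPBA, CH2Cl2, 0 °C to rt; then K2CO3 (cat.), MeOH, rt
Reagents that add atoms: mCPBA, OOC(=O)c1cccc(Cl)c1
Why: Baeyer–Villiger (Dakin-type) oxidation with migration of the electron-rich aryl group gives the aryl formate, which methanolysis should cleave to the C2-symmetric phenol.

Step 5
Reactants: 6 3,5-bis(benzyloxy)-4-methoxyphenol
Product: 8 2,4-bis(benzyloxy)-6-hydroxy-3-methoxybenzaldehyde, via 3,5-bis(benzyloxy)-2-(hydroxymethyl)-4-methoxyphenol 7 (not isolated)
Conditions: MgCl2 (1.5 equiv), Et3N, paraformaldehyde (excess), MeCN, reflux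
Reagents that add atoms: paraformaldehyde (as formaldehyde), C=O
Why: Magnesium-phenoxide-directed ortho-formylation (Casnati–Skattebøl) should give a single product because the para position is blocked and the two ortho positions are equivalent by symmetry; the intermediate salicyl alcohol is oxidized in the flask by hydride transfer to formaldehyde.

Step 6
Reactants: 9 3-hydroxy-4,5-dimethoxybenzaldehyde
Product: 10 3-(benzyloxy)-4,5-dimethoxybenzaldehyde
Conditions: BnBr (1.2 equiv), K2CO3, DMF, rt
Reagents that add atoms: benzyl bromide, BrCc1ccccc1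
Why: Williamson benzylation of the single phenol should be straightforward.

Step 7
Reactants: 10 3-(benzyloxy)-4,5-dimethoxybenzaldehyde
Product: 11 rac-2-[3-(benzyloxy)-4,5-dimethoxyphenyl]oxirane
Conditions: Me3S+ I−, NaH, DMSO/THF, 0 °C to rt; crude product used directly
Reagents that add atoms: trimethylsulfonium iodide, C[S+](C)C.[I-]
Why: Corey–Chaykovsky methylene transfer from dimethylsulfonium methylide to the aldehyde should give the racemic aryloxirane, whose configuration is irrelevant because C3 is set later.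

Step 8
Reactants: 8 2,4-bis(benzyloxy)-6-hydroxy-3-methoxybenzaldehyde; 11 rac-2-[3-(benzyloxy)-4,5-dimethoxyphenyl]oxirane
Product: 12 rac-2,4-bis(benzyloxy)-6-{2-[3-(benzyloxy)-4,5-dimethoxyphenyl]-2-hydroxyethoxy}-3-methoxybenzaldehyde
Conditions: K2CO3 (0.2 equiv), DMF, 80 °C
Reagents that add atoms: none
Why: Base-mediated SN2 opening of the oxirane by the only free phenoxide should occur at the unhindered terminal carbon and forge the O1–C2 ether; the carbinol center is racemic and is erased later.

Step 9
Reactants: 12 rac-2,4-bis(benzyloxy)-6-{2-[3-(benzyloxy)-4,5-dimethoxyphenyl]-2-hydroxyethoxy}-3-methoxybenzaldehyde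
Product: 13 rac-2,4-bis(benzyloxy)-6-{2-[3-(benzyloxy)-4,5-dimethoxyphenyl]-2-hydroxyethoxy}-3-methoxybenzoic acid
Conditions: NaClO2, NaH2PO4, 2-methyl-2-butene (large excess), t-BuOH/THF/H2O, 0 °C to rt
Reagents that add atoms: sodium chlorite, [Na+].[O-]Cl=O
Why: Pinnick oxidation converts the hindered aldehyde to the acid without touching the secondary alcohol, and the excess alkene scavenges hypochlorous acid before it can chlorinate the electron-rich ring A.

Step 10
Reactants: 13 rac-2,4-bis(benzyloxy)-6-{2-[3-(benzyloxy)-4,5-dimethoxyphenyl]-2-hydroxyethoxy}-3-methoxybenzoic acid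
Product: 14 rac-2,4-bis(benzyloxy)-6-{2-[3-(benzyloxy)-4,5-dimethoxyphenyl]-2-chloroethoxy}-3-methoxybenzoyl chloride
Conditions: 1-chloro-N,N,2-trimethylprop-1-en-1-amine (Ghosez's reagent, 2.2 equiv), CH2Cl2, 0 °C to rt; volatiles removed, crude 14 used at once
Reagents that add atoms: Ghosez's reagent, CC(C)=C(Cl)N(C)C
Why: The α-chloroenamine should convert the carboxylic acid to the acid chloride and the benzylic alcohol to the chloride under neutral conditions, leaving only an amide co-product that is harmless in the next step.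

Step 11
Reactants: 14 rac-2,4-bis(benzyloxy)-6-{2-[3-(benzyloxy)-4,5-dimethoxyphenyl]-2-chloroethoxy}-3-methoxybenzoyl chloride
Product: 15 (3R)-5,7-bis(benzyloxy)-3-[3-(benzyloxy)-4,5-dimethoxyphenyl]-6-methoxy-2,3-dihydro-4H-chromen-4-one
Conditions: NiCl2(dme) (15 mol %), 2,2'-(propane-2,2-diyl)bis(4-phenyl-4,5-dihydro-1,3-oxazole) (18 mol %; ligand enantiomer chosen for the 3R ketone), Mn powder (3 equiv), 2,6-dimethylbenzoic acid (0.75 equiv), 3 Å MS, DMA/THF 3:7, 20 °C, slow addition of 14 to a final 0.01 M
Reagents that add atoms: none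
Why: Proposed new method: zerovalent nickel carrying the chiral bis(oxazoline) inserts into the C4 acyl chloride of 14, Mn reduces the acyl nickel chloride to a monovalent acyl nickel, this abstracts the chlorine atom from C3 of the same molecule, and the planar benzylic radical is recaptured to a trivalent acyl(benzyl)nickel that reductively eliminates the C4–C3 bond. The closest known reaction type is the intermolecular enantioconvergent nickel-catalyzed reductive coupling of acid chlorides with racemic secondary benzylic chlorides to α-aryl ketones; a ring-closing version on a tethered aroyl chloride has not been shown. Ring C closes in a formal 6-exo-tet mode at C3 (the chloride leaves outside the ring) by way of a seven-membered nickelacycle. C3 is set by the ligand during radical capture and reductive elimination, so both enantiomers of 14 should converge on the 3R ketone, and the base-free, weakly acidic medium should keep this α-aryl ketone from enolizing. The step needs ring closure to win over oligomerization and over loss of the aryloxy group from C2; slow addition at high dilution, the short C2–O1 tether that keeps the C3 radical beside its own acyl nickel, and the slow β-scission of a benzylic radical to an aryloxyl radical are what should secure this.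

Step 12
Reactants: 15 (3R)-5,7-bis(benzyloxy)-3-[3-(benzyloxy)-4,5-dimethoxyphenyl]-6-methoxy-2,3-dihydro-4H-chromen-4-one
Product: 16 (3R)-5,7-dihydroxy-3-(3-hydroxy-4,5-dimethoxyphenyl)-6-methoxy-2,3-dihydro-4H-chromen-4-one
Conditions: H2 (1 atm), 10% Pd/C, EtOAc/THF, rt
Reagents that add atoms: none
Why: Neutral hydrogenolysis should remove all three aryl benzyl ethers without base or acid, so the enolizable C3 center is not disturbed, and the hydrogen-bonded vinylogous-ester-type C4 ketone resists reduction.

**Compound list**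

1 | methyl 3,5-dihydroxy-4-methoxybenzoate | COC(=O)c1cc(O)c(OC)c(O)c1 | starting material
2 | methyl 3,5-bis(benzyloxy)-4-methoxybenzoate | COC(=O)c1cc(OCc2ccccc2)c(OC)c(OCc2ccccc2)c1 | intermediate
3 | [3,5-bis(benzyloxy)-4-methoxyphenyl]methanol | OCc1cc(OCc2ccccc2)c(OC)c(OCc2ccccc2)c1 | intermediate
4 | 3,5-bis(benzyloxy)-4-methoxybenzaldehyde | O=Cc1cc(OCc2ccccc2)c(OC)c(OCc2ccccc2)c1 | intermediate
5 | 3,5-bis(benzyloxy)-4-methoxyphenyl formate | O=COc1cc(OCc2ccccc2)c(OC)c(OCc2ccccc2)c1 | intermediate
6 | 3,5-bis(benzyloxy)-4-methoxyphenol | Oc1cc(OCc2ccccc2)c(OC)c(OCc2ccccc2)c1 | intermediate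
7 | 3,5-bis(benzyloxy)-2-(hydroxymethyl)-4-methoxyphenol (present as its magnesium phenoxide) | OCc1c(O)cc(OCc2ccccc2)c(OC)c1OCc1ccccc1 | intermediate
8 | 2,4-bis(benzyloxy)-6-hydroxy-3-methoxybenzaldehyde | O=Cc1c(O)cc(OCc2ccccc2)c(OC)c1OCc1ccccc1 | intermediate
9 | 3-hydroxy-4,5-dimethoxybenzaldehyde | COc1cc(C=O)cc(O)c1OC | starting material
10 | 3-(benzyloxy)-4,5-dimethoxybenzaldehyde | COc1cc(C=O)cc(OCc2ccccc2)c1OC | intermediate
11 | rac-2-[3-(benzyloxy)-4,5-dimethoxyphenyl]oxirane | COc1cc(C2CO2)cc(OCc2ccccc2)c1OC | intermediate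
12 | rac-2,4-bis(benzyloxy)-6-{2-[3-(benzyloxy)-4,5-dimethoxyphenyl]-2-hydroxyethoxy}-3-methoxybenzaldehyde | COc1cc(C(O)COc2cc(OCc3ccccc3)c(OC)c(OCc3ccccc3)c2C=O)cc(OCc2ccccc2)c1OC | intermediate
13 | rac-2,4-bis(benzyloxy)-6-{2-[3-(benzyloxy)-4,5-dimethoxyphenyl]-2-hydroxyethoxy}-3-methoxybenzoic acid | COc1cc(C(O)COc2cc(OCc3ccccc3)c(OC)c(OCc3ccccc3)c2C(=O)O)cc(OCc2ccccc2)c1OC | intermediate
14 | rac-2,4-bis(benzyloxy)-6-{2-[3-(benzyloxy)-4,5-dimethoxyphenyl]-2-chloroethoxy}-3-methoxybenzoyl chloride | COc1cc(C(Cl)COc2cc(OCc3ccccc3)c(OC)c(OCc3ccccc3)c2C(Cl)=O)cc(OCc2ccccc2)c1OC | intermediate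
15 | (3R)-5,7-bis(benzyloxy)-3-[3-(benzyloxy)-4,5-dimethoxyphenyl]-6-methoxy-2,3-dihydro-4H-chromen-4-one | COc1cc([C@@H]2COc3cc(OCc4ccccc4)c(OC)c(OCc4ccccc4)c3C2=O)cc(OCc2ccccc2)c1OC | intermediate
16 | (3R)-5,7-dihydroxy-3-(3-hydroxy-4,5-dimethoxyphenyl)-6-methoxy-2,3-dihydro-4H-chromen-4-one | COc1cc([C@@H]2COc3cc(O)c(OC)c(O)c3C2=O)cc(O)c1OC | target

**Step count**

Total: 12 steps. Longest linear sequence: 10 steps (steps 1–5 and 8–12).

**Steps most likely to fail**

Step 11. The radical formed at C3 may be captured by an acyl nickel of another molecule (oligomerization), the aryloxy group at C2 may be expelled from the benzylic nickel species, or facial discrimination inside the constrained nickelacycle may be poor. The fallback uses known chemistry, sets out from 12 and comes back at 15. Dess–Martin oxidation of the secondary alcohol of 12 (CH2Cl2, NaHCO3, rt) should give the keto aldehyde 2,4-bis(benzyloxy)-6-{2-[3-(benzyloxy)-4,5-dimethoxyphenyl]-2-oxoethoxy}-3-methoxybenzaldehyde F1. An intramolecular crossed aldehyde–ketone benzoin reaction under N-heterocyclic carbene catalysis (triazolium precatalyst, Et3N, THF, rt) closes ring C at the same C3–C4 bond and gives racemic 5,7-bis(benzyloxy)-3-[3-(benzyloxy)-4,5-dimethoxyphenyl]-3-hydroxy-6-methoxychroman-4-one F2. Dehydration (SOCl2, pyridine, 0 °C) gives the isoflavone 5,7-bis(benzyloxy)-3-[3-(benzyloxy)-4,5-dimethoxyphenyl]-6-methoxy-4H-chromen-4-one F3. Asymmetric transfer hydrogenation with dynamic kinetic resolution (RuCl[(R,R)-TsDPEN](p-cymene), HCO2H/Et3N, EtOAc, 40 °C) should reduce C2=C3 and C4=O to the cis alcohol (3R,4R)-5,7-bis(benzyloxy)-3-[3-(benzyloxy)-4,5-dimethoxyphenyl]-6-methoxychroman-4-ol F4; the 4R center is expected from the usual aryl ketone model and 3R follows from the cis relationship. Buffered Dess–Martin oxidation at 0 °C then returns ketone 15 without a basic step at C3.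

Step 10. The acid chloride formed first may be trapped by the neighbouring secondary hydroxyl (seven-membered lactonization), and the electron-rich benzylic chloride may ionize or eliminate on concentration. The fallback sets out from 12 and comes back at 14, and changes the order of events so that no hydroxy acid meets an activating agent. Ghosez's reagent (1.1 equiv, CH2Cl2, 0 °C) converts the alcohol of 12 into rac-2,4-bis(benzyloxy)-6-{2-[3-(benzyloxy)-4,5-dimethoxyphenyl]-2-chloroethoxy}-3-methoxybenzaldehyde F5. Pinnick oxidation then gives rac-2,4-bis(benzyloxy)-6-{2-[3-(benzyloxy)-4,5-dimethoxyphenyl]-2-chloroethoxy}-3-methoxybenzoic acid F6; the β-aryloxy group should slow solvolysis of the chloride in the buffered medium. Oxalyl chloride with catalytic DMF, applied just before the nickel step, gives 14.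

Step 8. Attack of the hydrogen-bonded, weakly nucleophilic phenoxide of 8 may be slow, so that opening at the benzylic carbon and thermal rearrangement of the electron-rich oxirane compete. The fallback sets out from 6 and 11 and comes back at 12, and forms the ether before the formyl group is present. The more nucleophilic phenol 6 opens 11 at lower temperature (Cs2CO3 cat., DMF, 50 °C) to give rac-1-[3-(benzyloxy)-4,5-dimethoxyphenyl]-2-[3,5-bis(benzyloxy)-4-methoxyphenoxy]ethan-1-ol F7. Acetylation (Ac2O, pyridine) gives rac-1-[3-(benzyloxy)-4,5-dimethoxyphenyl]-2-[3,5-bis(benzyloxy)-4-methoxyphenoxy]ethyl acetate F8. Vilsmeier–Haack formylation (POCl3, DMF, 0 °C to rt; aqueous NaOAc) should go onto the more electron-rich ring A, whose two open positions are equivalent, to give rac-1-[3-(benzyloxy)-4,5-dimethoxyphenyl]-2-[3,5-bis(benzyloxy)-2-formyl-4-methoxyphenoxy]ethyl acetate F9. Methanolysis (K2CO3 cat., MeOH, rt) gives 12.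

**Further compounds**

F1 | step 11 | 2,4-bis(benzyloxy)-6-{2-[3-(benzyloxy)-4,5-dimethoxyphenyl]-2-oxoethoxy}-3-methoxybenzaldehyde | COc1cc(C(=O)COc2cc(OCc3ccccc3)c(OC)c(OCc3ccccc3)c2C=O)cc(OCc2ccccc2)c1OC
F2 | step 11 | rac-5,7-bis(benzyloxy)-3-[3-(benzyloxy)-4,5-dimethoxyphenyl]-3-hydroxy-6-methoxychroman-4-one | COc1cc(C2(O)COc3cc(OCc4ccccc4)c(OC)c(OCc4ccccc4)c3C2=O)cc(OCc2ccccc2)c1OC
F3 | step 11 | 5,7-bis(benzyloxy)-3-[3-(benzyloxy)-4,5-dimethoxyphenyl]-6-methoxy-4H-chromen-4-one | COc1cc(-c2coc3cc(OCc4ccccc4)c(OC)c(OCc4ccccc4)c3c2=O)cc(OCc2ccccc2)c1OC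
F4 | step 11 | (3R,4R)-5,7-bis(benzyloxy)-3-[3-(benzyloxy)-4,5-dimethoxyphenyl]-6-methoxychroman-4-ol | COc1cc([C@@H]2COc3cc(OCc4ccccc4)c(OC)c(OCc4ccccc4)c3[C@@H]2O)cc(OCc2ccccc2)c1OC
F5 | step 10 | rac-2,4-bis(benzyloxy)-6-{2-[3-(benzyloxy)-4,5-dimethoxyphenyl]-2-chloroethoxy}-3-methoxybenzaldehyde | COc1cc(C(Cl)COc2cc(OCc3ccccc3)c(OC)c(OCc3ccccc3)c2C=O)cc(OCc2ccccc2)c1OC
F6 | step 10 | rac-2,4-bis(benzyloxy)-6-{2-[3-(benzyloxy)-4,5-dimethoxyphenyl]-2-chloroethoxy}-3-methoxybenzoic acid | COc1cc(C(Cl)COc2cc(OCc3ccccc3)c(OC)c(OCc3ccccc3)c2C(=O)O)cc(OCc2ccccc2)c1OC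
F7 | step 8 | rac-1-[3-(benzyloxy)-4,5-dimethoxyphenyl]-2-[3,5-bis(benzyloxy)-4-methoxyphenoxy]ethan-1-ol | COc1cc(C(O)COc2cc(OCc3ccccc3)c(OC)c(OCc3ccccc3)c2)cc(OCc2ccccc2)c1OC
F8 | step 8 | rac-1-[3-(benzyloxy)-4,5-dimethoxyphenyl]-2-[3,5-bis(benzyloxy)-4-methoxyphenoxy]ethyl acetate | COc1cc(C(OC(C)=O)COc2cc(OCc3ccccc3)c(OC)c(OCc3ccccc3)c2)cc(OCc2ccccc2)c1OC
F9 | step 8 | rac-1-[3-(benzyloxy)-4,5-dimethoxyphenyl]-2-[3,5-bis(benzyloxy)-2-formyl-4-methoxyphenoxy]ethyl acetate | COc1cc(C(OC(C)=O)COc2cc(OCc3ccccc3)c(OC)c(OCc3ccccc3)c2C=O)cc(OCc2ccccc2)c1OC
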